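## The problem

The target **17**, (1R,1'R,2S,2'S)-4,4'-[(1E,3E)-buta-1,3-diene-1,4-diyl]bis(2-{2-[(2R)-3,3-dimethyloxiran-2-yl]ethyl}-2-methylcyclohex-3-en-1-ol), is a C2-symmetric C30H46O4 dimer. Two cyclohex-3-en-1-ol rings are joined through C4 and C4' by an (E,E)-butadiene, so that C3=C4–C7=C8–C8'=C7'–C4'=C3' is one conjugated tetraene. Each ring carries the contiguous pair C1 (secondary carbinol, R) and C2 (all-carbon quaternary centre, S), with the hydroxyl cis to the epoxyethyl chain and trans to the methyl group; the two centres are best set together, in a cyclic transition state that forms the C1–C2 bond itself. The third stereocentre of each half, the (R)-epoxide carbon, lies four bonds from C2, can neither direct nor be directed by the ring centres, and needs its own reagent control. The compound tolerates little: the trisubstituted epoxides open under Brønsted or Lewis acid, the cis C1 hydroxyl can reach the epoxide CH in a 6-exo opening to a tetrahydropyran, and the tetraene is sensitive to acid, electrophiles, oxygen and light. The enabling feature is that the only ring alkene, C3=C4, lies between quaternary C2 and diene-bearing C4: cutting it leaves a vinyl group on C2 and a methylidene on C4, and the open chain is then a homoallylic alcohol whose quaternary carbon bears vinyl, methyl and an epoxy chain, the imprint of a 6,7-epoxygeranyl unit added through its γ-carbon to an aldehyde.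

## Retrosynthesis

**17 ⇒ 15.** Both ring alkenes C3=C4 and C3'=C4' are cut, giving the acyclic C2-symmetric bis-epoxy hexaene diol **15** (vinyl on each quaternary carbon, methylidene on each end of the linker). Against a cut at the ring–linker bonds C4–C7, or at C2–C3, this cut touches no stereocentre and removes both rings at once. It also turns the C1/C2 pair into an acyclic stereodiad that a single addition can set. The forward step is a two-directional ring-closing metathesis: it has to close six-membered rings onto 1,1-disubstituted diene termini, choose correctly among six alkenes, and leave hydroxyls and epoxides alone. Placed last, it releases the target under neutral conditions.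

**15 ⇒ 2 × 13.** The central C8–C9 σ-bond of the linker is cut, giving two molecules of dienyl iodide **13**. The neighbouring cut (C6–C7 and C10–C11, a C4 bis-stannane coupled to two 2-bromoalkenes) would place alkenylpalladium on a 2-bromo-1,6-diene. That is the classical substrate for 5-exo Heck carbopalladation onto the C3 vinyl group. With the halide at the diene terminus C8, insertion would need a seven-membered ring and cannot compete. The forward reaction is a reductive homocoupling with retention of the E geometry.

**13 ⇒ 11 + 3.** The C3–C4 bond of **13** (the future ring C1–C2 bond) is cut to aldehyde **11** and (R,E)-6,7-epoxygeranyl pinacolboronate **3**. Forming the neighbouring C4–C5 bond instead would require an α-quaternary aldehyde whose centre is made separately. Here vinyl, methyl, chain and hydroxyl arrive in one step. The E geometry of **3** fixes the relative configuration through the chair transition state, and a chiral phosphoric acid fixes the absolute one. The epoxide is set earlier by an independent reagent, so the wrong combinations are diastereomers of **13**. Removing them should raise the enantiomeric purity of **13** above that of either asymmetric step.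

**3 ⇒ 2 ⇒ 1.** The C–B bond comes from the allylic C–OAc bond, and the epoxide from the 6,7-alkene of geranyl acetate **1**. Epoxidising at this stage uses the allylic acetate to deactivate the 2,3-alkene. Later intermediates have more alkenes and no such handle.

**11 ⇒ 10 ⇒ 9 ⇒ 7 + 8.** The aldehyde comes from ester **10**, the iodide from stannane **9**, and the C4–C5 bond of **9** from a Stille coupling of bromo ester **7** with (E)-1,2-bis(tributylstannyl)ethene **8**. The coupling is done at the ester stage because **7** has no second alkene for palladium to insert into, and heat and excess reagent do no harm. Tin is exchanged for iodine because a dienylstannane would be protodestannylated by the phosphoric acid of step 7, while a dienyl iodide is inert to it.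

**7 ⇒ 4 + 5.** The C2–C3 bond of the pentenoate is cut to the enolate of ethyl acetate **4** and 2,3-dibromopropene **5**; only the allylic bromide is displaced.

## Roads not taken

Alternative 1: The rings are cut at C1–C2 and C5–C6 (retro-Diels–Alder). Siloxydiene **A2** and butenone **A3** would combine under a chiral oxazaborolidinium Lewis acid to give **A1**, in which the ring, quaternary C2 and C1 are in place and the silyl enol ether marks C3=C4.
- Merits: one catalytic enantioselective step builds the ring and both ring stereocentres; the enol ether is a regiodefined handle for attaching the linker at C4; no metathesis inside a polyene is needed. In the reliability of the ring-forming event this road may well be better.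
- Weak points: the reacting diene terminus is fully substituted, so the methyl group must point inward in the s-cis conformer; such dienes are slow, and Mukaiyama–Michael addition and cation–olefin chemistry at the isopropylidene alkene compete. C1 arrives as an acetyl group and must become a hydroxyl by Baeyer–Villiger oxidation, with a peracid that would attack the enol ether and the trisubstituted alkene first. The epoxide cannot be present in the Lewis-acid step and needs a separate asymmetric epoxidation before the tetraene exists.
- Comparison: the extra redox and protecting steps would put this road well above nine steps. The chosen plan brings C1 in at the right oxidation level and the epoxide in from the start, with no protecting group, and pays with a less certain last step.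

Alternative 2: The same C1–C2 bonds as in step 7 are formed, but both at once and on the full chain. Dialdehyde **A5** would take up two molecules of **3** under the chiral acid to give **A4**, which is the same compound as **15**; the same double metathesis would follow.
- Merits: four stereocentres in one operation. The Stille coupling and a stannane homocoupling would be run at the achiral ester stage, so no tin–iodine exchange is needed and the route is one step shorter. All palladium and tin chemistry is finished before chiral material appears. In step count and convergence this road is better.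
- Weak points: **A5** is a polymerisable tetraene with two enolisable aldehydes, and it must sit with a Brønsted acid through two slow additions of a γ,γ-disubstituted boronate. Both additions need high catalyst control. The mono-adduct and the stereoisomeric bis-adducts differ only at centres more than ten bonds apart, so they can hardly be separated or analysed at the C34 stage.
- Comparison: the chosen plan runs the stereo-defining addition once, on the small monofunctional aldehyde **11**. Its outcome can be measured and upgraded at **13**, and the polyene appears only two steps from the end.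

Alternative 3: Each ring is cut at C2–C3. In **A7**, a symmetric tetraene with two terminal vinylsilanes and two cis-trisubstituted C1–C2 epoxides, a dialkylaluminium chloride would activate each epoxide; silicon-bearing C3 would attack C2 with inversion and silicon would be lost to leave C3=C4. The product **A6** has both rings and both C1/C2 pairs, with the side-chain epoxides held as diol acetonides.
- Merits: both quaternary centres follow stereospecifically from epoxide geometry and configuration, without catalyst control at the ring-forming stage; both rings close in one operation; silicon fixes the alkene position. In stereochemical certainty at the ring centres this road is at least equal to the chosen one.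
- Weak points: the cation developing at C4 is conjugated with the whole linker, so proton loss, E/Z scrambling and attack at remote positions compete with desilylation. The Lewis acid excludes the side-chain epoxides, which must be made at the very end by acetonide cleavage with acid on the tetraene, selective sulfonylation beside the ring hydroxyls and base closure. **A7** needs four stereodefined alkenes, two enantioenriched epoxides and two protected diols.
- Comparison: the chosen plan needs far fewer steps, no protecting group and no acid once the hydroxyl and epoxide share a molecule.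

Key step: step 9

Assumption: the D-fructose-derived Shi ketone is taken to give the (R)-epoxide at the isopropylidene terminus, as it does for other trisubstituted alkenes.
Assumption: the (S)-phosphoric acid is taken to deliver the allyl group to the Si face of **11**, by analogy with the Re-face preference of the (R)-acid; if the sense proves opposite, the (R)-acid is used.

## Route

Step 1
Reactants: 1 geranyl acetate [(2E)-3,7-dimethylocta-2,6-dien-1-yl acetate]
Product: 2 (2E)-5-[(2R)-3,3-dimethyloxiran-2-yl]-3-methylpent-2-en-1-yl acetate [(R)-6,7-epoxygeranyl acetate]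
Conditions: Shi ketone (1,2:4,5-di-O-isopropylidene-β-D-erythro-2,3-hexodiulo-2,6-pyranose, 0.3 equiv), Oxone (2KHSO5·KHSO4·K2SO4), K2CO3, Bu4NHSO4, aq. Na2B4O7/Na2H2EDTA, MeCN–CH2(OMe)2, 0 °C
Reagents that add atoms: potassium peroxymonosulfate (oxidant of Oxone), [K+].[O-]S(=O)(=O)OO
Why: Shi asymmetric epoxidation: the dioxirane formed from the ketone transfers oxygen through a spiro transition state to the electron-rich 6,7-alkene, the 2,3-alkene being deactivated by the allylic acetate; the ketone sets the (R)-epoxide carbon.

Step 2
Reactants: 2 (R)-6,7-epoxygeranyl acetate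
Product: 3 2-{(2E)-5-[(2R)-3,3-dimethyloxiran-2-yl]-3-methylpent-2-en-1-yl}-4,4,5,5-tetramethyl-1,3,2-dioxaborolane [(R,E)-6,7-epoxygeranyl pinacolboronate]
Conditions: Pd2(dba)3 (2.5 mol %), B2pin2 (1.1 equiv), DMSO, 50 °C
Reagents that add atoms: bis(pinacolato)diboron, CC1(C)OB(OC1(C)C)B1OC(C)(C)C(C)(C)O1
Why: Miyaura allylic borylation: oxidative addition of the allylic acetate to zerovalent palladium, transmetalation of the π-allylpalladium acetate with the diboron and reductive elimination at the primary terminus. The E geometry should hold because syn/anti exchange would need a σ-allyl at the tertiary carbon, and the alkyl epoxide is inert to zerovalent palladium.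

Step 3
Reactants: 4 ethyl acetate; 5 2,3-dibromoprop-1-ene
Product: 7 ethyl 4-bromopent-4-enoate, via lithium enolate of ethyl acetate 6 (not isolated)
Conditions: LiN(i-Pr)2 (1.05 equiv), THF, −78 °C; then 5, DMPU, −78 → −20 °C
Reagents that add atoms: none
Why: Ester enolate alkylation by SN2 displacement of the allylic bromide; the vinylic bromide does not react, and low temperature with a reactive allylic halide outruns Claisen self-condensation.

Step 4
Reactants: 7 ethyl 4-bromopent-4-enoate; 8 (E)-1,2-bis(tributylstannyl)ethene (3 equiv)
Product: 9 ethyl (5E)-4-methylidene-6-(tributylstannyl)hex-5-enoate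
Conditions: Pd(PPh3)4 (5 mol %), toluene, 90 °C, dark
Reagents that add atoms: none
Why: Stille coupling with retention at both alkenes gives the (E)-dienylstannane; the excess of 8 holds back a second coupling, and 7 has no other alkene into which the alkenylpalladium bromide could insert.

Step 5
Reactants: 9 ethyl (5E)-4-methylidene-6-(tributylstannyl)hex-5-enoate
Product: 10 ethyl (5E)-6-iodo-4-methylidenehex-5-enoate
Conditions: I2 (1.05 equiv), CH2Cl2, 0 °C; aq. Na2S2O3
Reagents that add atoms: iodine, II
Why: Iododestannylation is an ipso electrophilic substitution assisted by the β-tin effect; it retains the E geometry and is much faster than addition of iodine to the diene.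

Step 6
Reactants: 10 ethyl (5E)-6-iodo-4-methylidenehex-5-enoate
Product: 11 (5E)-6-iodo-4-methylidenehex-5-enal
Conditions: i-Bu2AlH (1.05 equiv), CH2Cl2, −78 °C; MeOH, then aq. KNaC4H4O6
Reagents that add atoms: none
Why: Partial ester reduction: the tetrahedral aluminium hemiacetal is stable at −78 °C and releases the aldehyde only on work-up; the iododiene is not hydroaluminated at this temperature.

Step 7
Reactants: 11 (5E)-6-iodo-4-methylidenehex-5-enal; 3 (R,E)-6,7-epoxygeranyl pinacolboronate (1.1 equiv)
Product: 13 (3S,4R,7E)-3-{2-[(2R)-3,3-dimethyloxiran-2-yl]ethyl}-8-iodo-3-methyl-6-methylideneocta-1,7-dien-4-ol, via pinacol borate ester 12 (not isolated)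
Conditions: (S)-TRIP [(S)-3,3'-bis(2,4,6-triisopropylphenyl)-1,1'-binaphthyl-2,2'-diyl hydrogen phosphate] (5 mol %), 4 Å MS, toluene, −30 °C; aq. NaHCO3
Reagents that add atoms: none
Why: Chiral-phosphoric-acid-catalysed allylboration through a closed chair Zimmerman–Traxler transition state: the E geometry of 3 places the epoxyethyl chain pseudo-equatorial and the methyl pseudo-axial, fixing C3 (S) relative to C4 (R), and the (S)-acid is expected to select the Si face of 11 and so the absolute configuration. The alcohol stays masked as borate 12 until the basic work-up, which keeps it from attacking the epoxide while acid is present; the dienyl iodide is inert.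

Step 8
Reactants: 13 (3S,4R,7E)-3-{2-[(2R)-3,3-dimethyloxiran-2-yl]ethyl}-8-iodo-3-methyl-6-methylideneocta-1,7-dien-4-ol (two molecules)
Product: 15 (3S,4R,7E,9E,13R,14S)-3,14-bis{2-[(2R)-3,3-dimethyloxiran-2-yl]ethyl}-3,14-dimethyl-6,11-dimethylidenehexadeca-1,7,9,15-tetraene-4,13-diol, via dienyl trimethylstannane 14 (not isolated)
Conditions: Pd(PPh3)4 (10 mol %), Me3SnSnMe3 (0.55 equiv), 1,4-dioxane, 70 °C, dark, 2,6-di-tert-butyl-4-methylphenol (trace)
Reagents that add atoms: none
Why: Palladium-catalysed distannane-mediated reductive homocoupling: half of 13 is stannylated in situ to 14, which undergoes Stille coupling with the remaining 13, both events with retention of the E geometry. Palladium sits at the diene terminus, from where insertion into the C3 vinyl group would need a seven-membered ring and cannot compete with transmetalation.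

Step 9
Reactants: 15 (3S,4R,7E,9E,13R,14S)-3,14-bis{2-[(2R)-3,3-dimethyloxiran-2-yl]ethyl}-3,14-dimethyl-6,11-dimethylidenehexadeca-1,7,9,15-tetraene-4,13-diol
Product: 17 (1R,1'R,2S,2'S)-4,4'-[(1E,3E)-buta-1,3-diene-1,4-diyl]bis(2-{2-[(2R)-3,3-dimethyloxiran-2-yl]ethyl}-2-methylcyclohex-3-en-1-ol), via half-closed monocyclic pentaene 16 (not isolated)
Conditions: second-generation Hoveyda–Grubbs catalyst RuCl2(H2IMes)(=CH-C6H4-2-O-i-Pr) (2 × 5 mol %), toluene (0.002 M), 60 °C, Ar sparge, dark
Reagents that add atoms: none
Why: Two-directional ring-closing olefin metathesis: the ruthenium alkylidene exchanges onto a C2 vinyl group with loss of ethene, the resulting neopentyl alkylidene adds across the C4 methylidene five atoms away, and cycloreversion of that ruthenacyclobutane forms C3=C4 and passes Ru=CH2 on to the next vinyl group. The closest known reaction type is ene–diene ring-closing metathesis onto the 2-methylidene terminus of a 1,3-diene to give 1-alkenylcyclohexenes. Each ring closes as a six-membered carbocycle with the new double bond endocyclic between C3 and C4; the half-closed pentaene 16 is the expected intermediate and reacts at its second end in the same way. No stereocentre is formed, and C1, C2 and the epoxide carbons are untouched under these neutral conditions. The step needs site selectivity among six alkenes: addition to the internal C7=C8 bond would give a seven-membered ring and cut the linker, and is disfavoured by ring size, 1,2-disubstitution and conjugation. High dilution and the hindered terminal alkenes suppress intermolecular metathesis, argon sparging removes ethene, and the trisubstituted, conjugated ring alkenes of the product should not re-enter the cycle. Free homoallylic hydroxyls and alkyl epoxides are tolerated by this catalyst class.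

## Compound list

1 | geranyl acetate, (2E)-3,7-dimethylocta-2,6-dien-1-yl acetate | CC(C)=CCC/C(C)=C/COC(C)=O | starting material
2 | (2E)-5-[(2R)-3,3-dimethyloxiran-2-yl]-3-methylpent-2-en-1-yl acetate | CC1(C)O[C@@H]1CC/C(C)=C/COC(C)=O | intermediate
3 | 2-{(2E)-5-[(2R)-3,3-dimethyloxiran-2-yl]-3-methylpent-2-en-1-yl}-4,4,5,5-tetramethyl-1,3,2-dioxaborolane | CC1(C)O[C@@H]1CC/C(C)=C/CB1OC(C)(C)C(C)(C)O1 | intermediate
4 | ethyl acetate | CCOC(C)=O | starting material
5 | 2,3-dibromoprop-1-ene | C=C(Br)CBr | starting material
6 | lithium 1-ethoxyethen-1-olate (lithium enolate of ethyl acetate) | C=C(OCC)O[Li] | intermediate (not isolated)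
7 | ethyl 4-bromopent-4-enoate | CCOC(=O)CCC(Br)=C | intermediate
8 | (E)-1,2-bis(tributylstannyl)ethene | CCCC[Sn](CCCC)(CCCC)/C=C/[Sn](CCCC)(CCCC)CCCC | starting material
9 | ethyl (5E)-4-methylidene-6-(tributylstannyl)hex-5-enoate | CCOC(=O)CCC(=C)/C=C/[Sn](CCCC)(CCCC)CCCC | intermediate
10 | ethyl (5E)-6-iodo-4-methylidenehex-5-enoate | CCOC(=O)CCC(=C)/C=C/I | intermediate
11 | (5E)-6-iodo-4-methylidenehex-5-enal | O=CCCC(=C)/C=C/I | intermediate
12 | 2-{[(3S,4R,7E)-3-{2-[(2R)-3,3-dimethyloxiran-2-yl]ethyl}-8-iodo-3-methyl-6-methylideneocta-1,7-dien-4-yl]oxy}-4,4,5,5-tetramethyl-1,3,2-dioxaborolane | CC1(C)O[C@@H]1CC[C@@](C)(C=C)[C@H](OB1OC(C)(C)C(C)(C)O1)CCC(=C)/C=C/I | intermediate (not isolated)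
13 | (3S,4R,7E)-3-{2-[(2R)-3,3-dimethyloxiran-2-yl]ethyl}-8-iodo-3-methyl-6-methylideneocta-1,7-dien-4-ol | CC1(C)O[C@@H]1CC[C@@](C)(C=C)[C@H](O)CCC(=C)/C=C/I | intermediate
14 | (3S,4R,7E)-3-{2-[(2R)-3,3-dimethyloxiran-2-yl]ethyl}-3-methyl-6-methylidene-8-(trimethylstannyl)octa-1,7-dien-4-ol | CC1(C)O[C@@H]1CC[C@@](C)(C=C)[C@H](O)CCC(=C)/C=C/[Sn](C)(C)C | intermediate (not isolated)
15 | (3S,4R,7E,9E,13R,14S)-3,14-bis{2-[(2R)-3,3-dimethyloxiran-2-yl]ethyl}-3,14-dimethyl-6,11-dimethylidenehexadeca-1,7,9,15-tetraene-4,13-diol | CC1(C)O[C@@H]1CC[C@@](C)(C=C)[C@H](O)CCC(=C)/C=C/C=C/C(=C)CC[C@@H](O)[C@](C)(C=C)CC[C@H]1OC1(C)C | intermediate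
16 | (1R,2S)-2-{2-[(2R)-3,3-dimethyloxiran-2-yl]ethyl}-4-[(1E,3E,8R,9S)-9-{2-[(2R)-3,3-dimethyloxiran-2-yl]ethyl}-8-hydroxy-9-methyl-5-methylideneundeca-1,3,10-trien-1-yl]-2-methylcyclohex-3-en-1-ol | CC1(C)O[C@@H]1CC[C@@]1(C)C=C(/C=C/C=C/C(=C)CC[C@@H](O)[C@](C)(C=C)CC[C@H]2OC2(C)C)CC[C@H]1O | intermediate (not isolated)
17 | (1R,1'R,2S,2'S)-4,4'-[(1E,3E)-buta-1,3-diene-1,4-diyl]bis(2-{2-[(2R)-3,3-dimethyloxiran-2-yl]ethyl}-2-methylcyclohex-3-en-1-ol) | CC1(C)O[C@@H]1CC[C@@]1(C)C=C(/C=C/C=C/C2=C[C@](C)(CC[C@H]3OC3(C)C)[C@H](O)CC2)CC[C@H]1O | target

## Step count and least certain steps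

Total: 9 steps. Longest linear sequence: 7 steps (steps 3–9, from ethyl acetate and 2,3-dibromopropene); the boronate branch (steps 1 and 2) joins at step 7.

**Step 9 (key step).** The most likely failure is incomplete or unselective metathesis. The conjugated polyene can hold the ruthenium as an unreactive vinylalkylidene, both terminal alkene types are hindered and initiate slowly, and at longer reaction times attack at C7=C8, oligomerisation and ruthenium hydride isomerisation of the tetraene gain ground. The fallback closes each ring before the halves are joined. Starting from **13**, the same catalyst should close the ring of this simpler triene, whose iodoalkene is an electron-poor spectator, to give (1R,2S)-2-{2-[(2R)-3,3-dimethyloxiran-2-yl]ethyl}-4-[(E)-2-iodoethenyl]-2-methylcyclohex-3-en-1-ol F1. Reductive homocoupling of F1 under the conditions of step 8 then returns to the route at **17**.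

**Step 7.** Loss of enantio- and diastereocontrol is the main risk: the γ,γ-disubstituted boronate reacts slowly, so warming may be needed and the uncatalysed pathway then competes. The acid may also open or rearrange the trisubstituted epoxide. The fallback keeps acid and epoxide apart. Geranyl acetate **1** is borylated as in step 2 to geranyl pinacolboronate F2, which adds to **11** under the same acid, or under a chiral diol·SnCl4 system that an epoxide would not survive. This gives (3S,4R,7E)-8-iodo-3-methyl-6-methylidene-3-(4-methylpent-3-en-1-yl)octa-1,7-dien-4-ol F3. Shi epoxidation of F3 at its only trisubstituted, electron-rich alkene (the vinyl group, the 1,1-disubstituted diene terminus and the iodoalkene being poor substrates) returns to the route at **13**.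

**Step 8.** The one-pot sequence may stall at a mixture of **13** and **14**, or lose halide and tin by protodemetalation to the terminal diene. At 70 °C the Me3SnI formed may also assist attack of the C4 hydroxyl on the epoxide. The fallback separates the two events and runs the coupling cold. Half of **13** is stannylated with Bu3SnSnBu3 and PdCl2(PPh3)2 to (3S,4R,7E)-3-{2-[(2R)-3,3-dimethyloxiran-2-yl]ethyl}-3-methyl-6-methylidene-8-(tributylstannyl)octa-1,7-dien-4-ol F4. F4 is then joined to the other half of **13** with copper thiophene-2-carboxylate, Cu(O2CC4H3S), in NMP at 0 °C, returning to the route at **15**.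

**Step 4.** Over-coupling of **9** with a second molecule of **7** to a symmetric triene diester, slow oxidative addition of the 2-bromoalkene, and protodestannylation on silica are the likely losses. The fallback is tin-free. Starting from **7**, Sonogashira coupling with ethynyltrimethylsilane (PdCl2(PPh3)2, CuI, Et3N) gives ethyl 4-methylidene-6-(trimethylsilyl)hex-5-ynoate F5. Desilylation with K2CO3 in ethanol gives ethyl 4-methylidenehex-5-ynoate F6, and hydrozirconation with Cp2Zr(H)Cl followed by iodine returns to the route at **10**.

## Further compounds

F1 | step 9 | (1R,2S)-2-{2-[(2R)-3,3-dimethyloxiran-2-yl]ethyl}-4-[(E)-2-iodoethenyl]-2-methylcyclohex-3-en-1-ol | CC1(C)O[C@@H]1CC[C@@]1(C)C=C(/C=C/I)CC[C@H]1O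
F2 | step 7 | 2-[(2E)-3,7-dimethylocta-2,6-dien-1-yl]-4,4,5,5-tetramethyl-1,3,2-dioxaborolane (geranyl pinacolboronate) | CC(C)=CCC/C(C)=C/CB1OC(C)(C)C(C)(C)O1
F3 | step 7 | (3S,4R,7E)-8-iodo-3-methyl-6-methylidene-3-(4-methylpent-3-en-1-yl)octa-1,7-dien-4-ol | CC(C)=CCC[C@@](C)(C=C)[C@H](O)CCC(=C)/C=C/I
F4 | step 8 | (3S,4R,7E)-3-{2-[(2R)-3,3-dimethyloxiran-2-yl]ethyl}-3-methyl-6-methylidene-8-(tributylstannyl)octa-1,7-dien-4-ol | CC1(C)O[C@@H]1CC[C@@](C)(C=C)[C@H](O)CCC(=C)/C=C/[Sn](CCCC)(CCCC)CCCC
F5 | step 4 | ethyl 4-methylidene-6-(trimethylsilyl)hex-5-ynoate | CCOC(=O)CCC(=C)C#C[Si](C)(C)C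
F6 | step 4 | ethyl 4-methylidenehex-5-ynoate | CCOC(=O)CCC(=C)C#C
A1 | alternative 1 | 1-[(1R,2S)-4-{[tert-butyl(dimethyl)silyl]oxy}-2-methyl-2-(4-methylpent-3-en-1-yl)cyclohex-3-en-1-yl]ethan-1-one | CC(C)=CCC[C@@]1(C)C=C(O[Si](C)(C)C(C)(C)C)CC[C@H]1C(C)=O
A2 | alternative 1 | tert-butyl{[(3E)-4,8-dimethylnona-1,3,7-trien-2-yl]oxy}dimethylsilane | C=C(O[Si](C)(C)C(C)(C)C)/C=C(\C)CCC=C(C)C
A3 | alternative 1 | but-3-en-2-one (butenone) | C=CC(C)=O
A4 | alternative 2 | (3S,4R,7E,9E,13R,14S)-3,14-bis{2-[(2R)-3,3-dimethyloxiran-2-yl]ethyl}-3,14-dimethyl-6,11-dimethylidenehexadeca-1,7,9,15-tetraene-4,13-diol (identical with 15) | CC1(C)O[C@@H]1CC[C@@](C)(C=C)[C@H](O)CCC(=C)/C=C/C=C/C(=C)CC[C@@H](O)[C@](C)(C=C)CC[C@H]1OC1(C)C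
A5 | alternative 2 | (5E,7E)-4,9-dimethylidenedodeca-5,7-dienedial | O=CCCC(=C)/C=C/C=C/C(=C)CCC=O
A6 | alternative 3 | (1R,1'R,2S,2'S)-4,4'-[(1E,3E)-buta-1,3-diene-1,4-diyl]bis(2-methyl-2-{2-[(4S)-2,2,5,5-tetramethyl-1,3-dioxolan-4-yl]ethyl}cyclohex-3-en-1-ol) | CC1(C)OC(C)(C)[C@@H](O1)CC[C@@]1(C)C=C(/C=C/C=C/C2=C[C@](C)(CC[C@@H]3OC(C)(C)OC3(C)C)[C@H](O)CC2)CC[C@H]1O
A7 | alternative 3 | (1Z,3E,5E,7Z)-2,7-bis{2-[(2R,3S)-3-methyl-3-{2-[(4S)-2,2,5,5-tetramethyl-1,3-dioxolan-4-yl]ethyl}oxiran-2-yl]ethyl}-1,8-bis(trimethylsilyl)octa-1,3,5,7-tetraene | C[Si](C)(C)/C=C(/CC[C@H]1O[C@@]1(C)CC[C@@H]1OC(C)(C)OC1(C)C)\C=C\C=C\C(=C/[Si](C)(C)C)CC[C@H]1O[C@@]1(C)CC[C@@H]1OC(C)(C)OC1(C)C
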